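**Retrosynthetic overview**

1. 33 ⇐ 22: ester hydrolysis, reduction of a C2 ketone from the α face, oxidation of C18 to the acid, and a 1,2-carbonyl transposition C3 → C2 through a 2-phenylthio ketone.
2. 22 ⇐ 21: one cationic bicyclisation; opening of the C3–C4 epoxide forms C4–C5 (ring A first), then C9–C10 (ring B), and the allylsilane leaves the C8=C17 methylene.
3. Feature used: the trans-fused decalin (rings A and B), whose C4, C5, C10 and 9βH-C9 centres are those of a chair–chair folded chain in which C7 and C11 are cis on the C8=C9 olefin.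
4. 21 ⇐ 7 + 2 × 8 + 17: two acetoacetate-dianion homologations (C6–C7, C11–C12); C8=C9 is fixed as an (E)-enol triflate and coupled with Me3SiCH2MgCl only after the second homologation; C13=C14 is fixed as a (Z)-enol phosphate and methylated with Me2CuLi.
5. 7 ⇐ 1: allylic oxidation at C18 and Sharpless epoxidation, which sets C3/C4 and with them the absolute configuration.

Key step: step 14

Remark: labdane numbering is used for all intermediates, acyclic ones included; the required C8=C9 geometry (C7 and C11 cis, neryl-type) carries the descriptor E wherever C8 bears OTf or CH2SiMe3.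

**Route**

Step 1
Reactants: 1 geranyl acetate
Product: 2 (2E,6E)-8-hydroxy-3,7-dimethylocta-2,6-dien-1-yl acetate
Conditions: SeO2 (cat.), salicylic acid (cat.), t-BuOOH (70% aq.), CH2Cl2, rt
Reagents that add atoms: selenium dioxide O=[Se]=O (oxygen carrier); tert-butyl hydroperoxide CC(C)(C)OO (terminal oxidant)
Why: Catalytic SeO2 allylic oxidation (ene reaction, then 2,3-sigmatropic shift) attacks the (E)-methyl group of the electron-rich terminal olefin, while the olefin next to the allylic acetate is deactivated.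

Step 2
Reactants: 2 (2E,6E)-8-hydroxy-3,7-dimethylocta-2,6-dien-1-yl acetate
Product: 3 (2E)-5-[(2S,3S)-3-(hydroxymethyl)-3-methyloxiran-2-yl]-3-methylpent-2-en-1-yl acetate
Conditions: Ti(OiPr)4 (cat.), L-(+)-diethyl tartrate (cat.), t-BuOOH (anhydrous), 4 Å MS, CH2Cl2, −20 °C
Reagents that add atoms: tert-butyl hydroperoxide CC(C)(C)OO
Why: Sharpless asymmetric epoxidation reacts only at the olefin of the free allylic alcohol, and the L-(+)-tartrate ligand delivers oxygen to the face that gives the (2S,3S)-epoxy alcohol, which fixes C3 and C4 and with them the absolute configuration of the whole route.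

Step 3
Reactants: 3 epoxy alcohol acetate
Product: 4 (2E)-5-[(2S,3S)-3-(tert-butyldimethylsilyloxymethyl)-3-methyloxiran-2-yl]-3-methylpent-2-en-1-yl acetate
Conditions: TBSCl, imidazole, DMF, 0 °C → rt
Reagents that add atoms: tert-butyldimethylsilyl chloride CC(C)(C)[Si](C)(C)Cl
Why: Imidazole-promoted silylation of the primary alcohol blocks Payne rearrangement and leaves a non-nucleophilic C18 substituent for the later Lewis-acid step.

Step 4
Reactants: 4 silyl ether acetate
Product: 5 (2E)-5-[(2S,3S)-3-(tert-butyldimethylsilyloxymethyl)-3-methyloxiran-2-yl]-3-methylpent-2-en-1-ol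
Conditions: K2CO3, MeOH, 0 °C
Reagents that add atoms: none
Why: Mild transesterification (methanolysis) removes the acetate, while the trisubstituted epoxide and the primary silyl ether are stable to K2CO3 in methanol at 0 °C.

Step 5
Reactants: 5 epoxy allylic alcohol
Product: 7 (2S,3S)-3-[(3E)-5-bromo-3-methylpent-3-en-1-yl]-2-(tert-butyldimethylsilyloxymethyl)-2-methyloxirane, via allylic mesylate 6 (not isolated)
Conditions: MsCl, Et3N, CH2Cl2, −40 °C; then LiBr, THF, 0 °C
Reagents that add atoms: methanesulfonyl chloride CS(=O)(=O)Cl (atoms kept only in 6); lithium bromide [Li+].[Br-]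
Why: Mesylation followed by SN2 displacement with bromide at low temperature gives the primary allylic bromide without allylic transposition and without opening the epoxide.

Step 6
Reactants: 7 epoxy allylic bromide; 8 methyl acetoacetate
Product: 10 methyl (6E)-9-[(2S,3S)-3-(tert-butyldimethylsilyloxymethyl)-3-methyloxiran-2-yl]-7-methyl-3-oxonon-6-enoate, via sodium lithium acetoacetate dianion 9 (not isolated)
Conditions: 8, NaH, THF, 0 °C; n-BuLi, 0 °C; then 7, 0 °C; aq. NH4Cl
Reagents that add atoms: sodium hydride [Na+].[H-] and n-butyllithium [Li]CCCC (counter-ions of 9 only)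
Why: γ-Alkylation of the acetoacetate dianion, whose more basic terminal carbanion displaces the allylic bromide by SN2 and forms the C6–C7 bond, the epoxide being inert to the enolate at 0 °C.

Step 7
Reactants: 10 β-keto ester
Product: 11 methyl (2E,6E)-9-[(2S,3S)-3-(tert-butyldimethylsilyloxymethyl)-3-methyloxiran-2-yl]-7-methyl-3-(trifluoromethylsulfonyloxy)nona-2,6-dienoate
Conditions: Tf2O, aq. Me4NOH, hexanes, 5 °C
Reagents that add atoms: trifluoromethanesulfonic anhydride O=S(=O)(OS(=O)(=O)C(F)(F)F)C(F)(F)F
Why: O-Triflation of the β-keto ester enolate under two-phase conditions with the non-chelating tetramethylammonium counter-ion gives the (E)-enol triflate, in which C7 and the ester carbon C11 are cis as the C9 centre will require, and the epoxide meets the anhydride only in a hydroxide-buffered mixture.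

Step 8
Reactants: 11 (E)-enol triflate ester
Product: 12 (2E,6E)-9-[(2S,3S)-3-(tert-butyldimethylsilyloxymethyl)-3-methyloxiran-2-yl]-1-hydroxy-7-methylnona-2,6-dien-3-yl trifluoromethanesulfonate
Conditions: i-Bu2AlH, CH2Cl2, −78 °C; aq. potassium sodium tartrate
Reagents that add atoms: none
Why: 1,2-Reduction of the enoate ester by the aluminium hydride at −78 °C gives the allylic alcohol and leaves the vinyl triflate, the epoxide and the silyl ether untouched.

Step 9
Reactants: 12 triflate allylic alcohol
Product: 14 (2E,6E)-1-bromo-9-[(2S,3S)-3-(tert-butyldimethylsilyloxymethyl)-3-methyloxiran-2-yl]-7-methylnona-2,6-dien-3-yl trifluoromethanesulfonate, via allylic mesylate 13 (not isolated)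
Conditions: MsCl, Et3N, CH2Cl2, −40 °C; then LiBr, THF, 0 °C
Reagents that add atoms: methanesulfonyl chloride CS(=O)(=O)Cl (atoms kept only in 13); lithium bromide [Li+].[Br-]
Why: Mesylation and SN2 bromide displacement as in step 5, the electron-withdrawing triflyloxy group making this allylic bromide resistant to ionisation.

Step 10
Reactants: 14 triflate allylic bromide; 8 methyl acetoacetate
Product: 16 methyl (6E,10E)-13-[(2S,3S)-3-(tert-butyldimethylsilyloxymethyl)-3-methyloxiran-2-yl]-11-methyl-3-oxo-7-(trifluoromethylsulfonyloxy)trideca-6,10-dienoate, via dilithium acetoacetate dianion 15 (not isolated)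
Conditions: 8, LiN(i-Pr)2 (2.1 equiv), THF, 0 °C; then 14, −20 → 0 °C; aq. NH4Cl
Reagents that add atoms: lithium diisopropylamide [Li+].CC(C)[N-]C(C)C (counter-ions of 15 only)
Why: A second γ-alkylation of an acetoacetate dianion forms C11–C12 by SN2 on the primary allylic bromide, which is much faster than any attack of the carbanion on the vinyl triflate; the dianion is made here with two equivalents of the non-nucleophilic lithium amide so that no alkyllithium or hydride can meet the triflate or the allylic bromide.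

Step 11
Reactants: 16 triflate β-keto ester; 17 (trimethylsilyl)methylmagnesium chloride
Product: 18 methyl (6E,10E)-13-[(2S,3S)-3-(tert-butyldimethylsilyloxymethyl)-3-methyloxiran-2-yl]-11-methyl-3-oxo-7-[(trimethylsilyl)methyl]trideca-6,10-dienoate
Conditions: Me3SiCH2MgCl (3 equiv), Pd(PPh3)4 (cat.), THF, 0 °C → rt; aq. NH4Cl
Reagents that add atoms: none
Why: Kumada coupling under zerovalent-palladium catalysis replaces the triflate with retention of olefin geometry while the keto ester is masked as its magnesium enolate by the first equivalent of Grignard reagent, and the silylmethyl group is introduced only at this point because a C11 allylic bromide already carrying the C17 silane would be prone to 1,4-elimination to a diene.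

Step 12
Reactants: 18 allylsilane β-keto ester
Product: 20 methyl (2Z,6E,10E)-13-[(2S,3S)-3-(tert-butyldimethylsilyloxymethyl)-3-methyloxiran-2-yl]-3-(diethoxyphosphoryloxy)-11-methyl-7-[(trimethylsilyl)methyl]trideca-2,6,10-trienoate, via sodium enolate 19 (not isolated)
Conditions: NaH, Et2O, 0 °C; then ClP(O)(OEt)2, 0 °C
Reagents that add atoms: diethyl chlorophosphate CCOP(=O)(Cl)OCC; sodium hydride [Na+].[H-] (counter-ion of 19 only)
Why: O-Phosphorylation of the chelated sodium enolate gives the (Z)-enol phosphate (phosphate cis to the ester), which fixes the C13=C14 geometry.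

Step 13
Reactants: 20 (Z)-enol phosphate
Product: 21 methyl (2E,6E,10E)-13-[(2S,3S)-3-(tert-butyldimethylsilyloxymethyl)-3-methyloxiran-2-yl]-3,11-dimethyl-7-[(trimethylsilyl)methyl]trideca-2,6,10-trienoate (C7 and C11 cis on C8=C9)
Conditions: Me2CuLi (from MeLi and CuI), Et2O, −78 → −45 °C; aq. NH4Cl
Reagents that add atoms: lithium dimethylcuprate [Li+].C[Cu-]C (made from methyllithium [Li]C and CuI)
Why: Addition–elimination of the cuprate on the β-phosphoryloxy enoate replaces phosphate by methyl with retention and gives the (13E)-enoate, the allylsilane and the epoxide being inert to the cuprate at low temperature.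

Step 14
Reactants: 21 epoxy allylsilane tetraenoate
Product: 22 methyl 18-(tert-butyldimethylsilyloxy)-3β-hydroxy-9βH-labda-8(17),13E-dien-15-oate
Conditions: MeAlCl2 (2 equiv), CH2Cl2, −94 → −78 °C; then Et3N, MeOH/H2O
Reagents that add atoms: none
Why: MeAlCl2 binds the epoxide oxygen, the C4–O bond ionises at the tertiary carbon, C5 of the (E)-C5=C10 olefin attacks C4 anti to the departing oxygen, the C10 cation is captured by C9 of the allylsilane and the β-silyl cation loses Me3Si, leaving only the C8=C17 methylene. The closest known reaction type is the Lewis-acid-promoted epoxy-polyene cyclisation with Sakurai-type allylsilane termination. Ring A closes 6-endo on the C5=C10 olefin through a chair, and ring B closes 6-endo on the C8=C9 olefin through a second chair. C4 is inverted, so the silyloxymethyl group trans to C2 in the epoxide becomes equatorial C18 (α); C5 and C10 arise from anti addition across the (E)-olefin (trans fusion, 5α-H, 10β-methyl); C9 follows from the olefin geometry, C11 cis to C7 becoming axial (α side chain, 9β-H); C3 keeps its configuration and ends as the equatorial 3β-alcohol. The step needs complete bicyclisation through the chair–chair fold instead of arrest after ring A or a boat-like ring B (which would give the C9 epimer), and this is secured by the high nucleophilicity of the allylsilane, the low temperature and the electron-poor enoate terminus, which does not compete for the cation.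

Step 15
Reactants: 22 bicyclic 3β-alcohol
Product: 23 methyl 18-(tert-butyldimethylsilyloxy)-3-oxo-9βH-labda-8(17),13E-dien-15-oate
Conditions: Dess–Martin periodinane, CH2Cl2, rt
Reagents that add atoms: none
Why: Dess–Martin oxidation converts the hindered secondary alcohol into the ketone under neutral conditions that leave the alkenes, the ester and the silyl ether alone.

Step 16
Reactants: 23 3-ketone
Product: 25 methyl 18-(tert-butyldimethylsilyloxy)-3-oxo-2α-(phenylthio)-9βH-labda-8(17),13E-dien-15-oate, via lithium enolate 24 (not isolated)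
Conditions: LiN(SiMe3)2 (1.05 equiv), THF, −78 °C; then PhSSO2Ph, −78 °C
Reagents that add atoms: S-phenyl benzenethiosulfonate O=S(=O)(Sc1ccccc1)c1ccccc1; lithium hexamethyldisilazide [Li+].C[Si](C)(C)[N-][Si](C)(C)C (counter-ion of 24 only)
Why: α-Sulfenylation of the kinetic lithium enolate, which can form only toward C2 because C4 is quaternary, with the electrophile entering from the α face away from the axial C19 and C20 methyls to give the equatorial 2α-sulfide, one equivalent of amide at −78 °C not deprotonating the enoate.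

Step 17
Reactants: 25 2α-phenylthio 3-ketone
Product: 26 methyl 18-(tert-butyldimethylsilyloxy)-3β-hydroxy-2α-(phenylthio)-9βH-labda-8(17),13E-dien-15-oate
Conditions: NaBH4, MeOH/THF, 0 °C
Reagents that add atoms: none
Why: Borohydride reduction by axial hydride attack from the α face gives the equatorial 3β-alcohol, cis to H2β, and does not touch the ester.

Step 18
Reactants: 26 β-hydroxy sulfide
Product: 27 methyl 18-(tert-butyldimethylsilyloxy)-2-(phenylthio)-9βH-labda-2,8(17),13E-trien-15-oate
Conditions: Burgess reagent, toluene, 70 °C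
Reagents that add atoms: none
Why: Burgess dehydration (thermal syn elimination of the sulfamate ester) removes the C3 oxygen together with the cis, sulfur-acidified H2β, the only β-hydrogen available because C4 is quaternary, and gives the vinyl sulfide under neutral conditions that spare the enoate.

Step 19
Reactants: 27 vinyl sulfide
Product: 28 methyl 18-(tert-butyldimethylsilyloxy)-2-oxo-9βH-labda-8(17),13E-dien-15-oate
Conditions: HgCl2, CaCO3, MeCN/H2O (4:1), 50 °C
Reagents that add atoms: water O
Why: Hydrolysis of the vinyl sulfide assisted by thiophilic divalent mercury (protonation at C3, addition of water to the C2 thionium ion, loss of thiolate) leaves the C2 ketone and completes the 1,2-carbonyl transposition, HgCl2 being too weak an electrophile to oxymercurate the alkenes.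

Step 20
Reactants: 28 2-ketone silyl ether
Product: 29 methyl 18-hydroxy-2-oxo-9βH-labda-8(17),13E-dien-15-oate
Conditions: HF·pyridine, pyridine, THF, 0 °C → rt
Reagents that add atoms: none
Why: Fluoride-mediated desilylation frees the C18 alcohol only after the carbonyl has left C3, so that no β-hydroxy ketone prone to retro-aldol loss of C18 is ever formed.

Step 21
Reactants: 29 keto alcohol
Product: 30 methyl 2,18-dioxo-9βH-labda-8(17),13E-dien-15-oate (C18 aldehyde)
Conditions: Dess–Martin periodinane, CH2Cl2, rt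
Reagents that add atoms: none
Why: Dess–Martin oxidation of the neopentyl primary alcohol gives the aldehyde, which cannot epimerise because C4 is quaternary.

Step 22
Reactants: 30 keto aldehyde
Product: 31 15-methoxy-2,15-dioxo-9βH-labda-8(17),13E-dien-18-oic acid
Conditions: NaClO2, NaH2PO4, 2-methyl-2-butene, t-BuOH/H2O, rt
Reagents that add atoms: sodium chlorite [Na+].[O-]Cl=O
Why: Pinnick oxidation converts the aldehyde into the acid while 2-methyl-2-butene scavenges hypochlorous acid and protects the alkenes, the resulting γ-keto acid being stable to decarboxylation.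

Step 23
Reactants: 31 2-keto acid
Product: 32 2β-hydroxy-15-methoxy-15-oxo-9βH-labda-8(17),13E-dien-18-oic acid
Conditions: NaBH4, MeOH, 0 °C; dilute aqueous acid work-up
Reagents that add atoms: none
Why: Borohydride reduction of the C2 ketone takes hydride from the α face because the β face is blocked by the syn-axial C19 and C20 methyls, which sets C2 as the axial 2β-alcohol, carboxylate and enoate being inert.

Step 24
Reactants: 32 hydroxy acid methyl ester
Product: 33 2β-hydroxy-9βH-labda-8(17),13E-diene-15,18-dioic acid (target)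
Conditions: LiOH, THF/MeOH/H2O, 45 °C; then dilute HCl to pH 3, 0 °C
Reagents that add atoms: lithium hydroxide [Li+].[OH-]
Why: Saponification of the methyl enoate and acidification give the diacid, and the axial 2β-hydroxyl and the equatorial α-carboxyl at C4 lie on opposite faces of ring A and cannot lactonise.

**Compound list**

1 | geranyl acetate | CC(C)=CCC/C(C)=C/COC(C)=O | starting material
2 | (2E,6E)-8-hydroxy-3,7-dimethylocta-2,6-dien-1-yl acetate | OC/C(C)=C/CC/C(C)=C/COC(C)=O | intermediate
3 | (2E)-5-[(2S,3S)-3-(hydroxymethyl)-3-methyloxiran-2-yl]-3-methylpent-2-en-1-yl acetate | OC[C@]1(C)O[C@H]1CC/C(C)=C/COC(C)=O | intermediate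
4 | tert-butyldimethylsilyl ether of 3 | CC(C)(C)[Si](C)(C)OC[C@]1(C)O[C@H]1CC/C(C)=C/COC(C)=O | intermediate
5 | (2E)-5-[(2S,3S)-3-(tert-butyldimethylsilyloxymethyl)-3-methyloxiran-2-yl]-3-methylpent-2-en-1-ol | CC(C)(C)[Si](C)(C)OC[C@]1(C)O[C@H]1CC/C(C)=C/CO | intermediate
6 | methanesulfonate of 5 | CC(C)(C)[Si](C)(C)OC[C@]1(C)O[C@H]1CC/C(C)=C/COS(C)(=O)=O | intermediate (not isolated)
7 | (2S,3S)-3-[(3E)-5-bromo-3-methylpent-3-en-1-yl]-2-(tert-butyldimethylsilyloxymethyl)-2-methyloxirane | CC(C)(C)[Si](C)(C)OC[C@]1(C)O[C@H]1CC/C(C)=C/CBr | intermediate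
8 | methyl acetoacetate | COC(=O)CC(C)=O | starting material
9 | sodium lithium dianion of methyl acetoacetate | [Na+].[Li+].[CH2-]C(=O)[CH-]C(=O)OC | intermediate (not isolated)
10 | methyl (6E)-9-[(2S,3S)-3-(tert-butyldimethylsilyloxymethyl)-3-methyloxiran-2-yl]-7-methyl-3-oxonon-6-enoate | CC(C)(C)[Si](C)(C)OC[C@]1(C)O[C@H]1CC/C(C)=C/CCC(=O)CC(=O)OC | intermediate
11 | (2E)-enol triflate of 10 (C7 and C11 cis) | CC(C)(C)[Si](C)(C)OC[C@]1(C)O[C@H]1CC/C(C)=C/CC/C(OS(=O)(=O)C(F)(F)F)=C\C(=O)OC | intermediate
12 | allylic alcohol from 11 (C11 carbinol, C8 triflate) | CC(C)(C)[Si](C)(C)OC[C@]1(C)O[C@H]1CC/C(C)=C/CC/C(OS(=O)(=O)C(F)(F)F)=C\CO | intermediate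
13 | methanesulfonate of 12 | CC(C)(C)[Si](C)(C)OC[C@]1(C)O[C@H]1CC/C(C)=C/CC/C(OS(=O)(=O)C(F)(F)F)=C\COS(C)(=O)=O | intermediate (not isolated)
14 | allylic bromide from 12 (C11 bromide, C8 triflate) | CC(C)(C)[Si](C)(C)OC[C@]1(C)O[C@H]1CC/C(C)=C/CC/C(OS(=O)(=O)C(F)(F)F)=C\CBr | intermediate
15 | dilithium dianion of methyl acetoacetate | [Li+].[Li+].[CH2-]C(=O)[CH-]C(=O)OC | intermediate (not isolated)
16 | methyl (6E,10E)-13-[(2S,3S)-3-(tert-butyldimethylsilyloxymethyl)-3-methyloxiran-2-yl]-11-methyl-3-oxo-7-(trifluoromethylsulfonyloxy)trideca-6,10-dienoate | CC(C)(C)[Si](C)(C)OC[C@]1(C)O[C@H]1CC/C(C)=C/CC/C(OS(=O)(=O)C(F)(F)F)=C\CCC(=O)CC(=O)OC | intermediate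
17 | (trimethylsilyl)methylmagnesium chloride | C[Si](C)(C)C[Mg]Cl | starting material
18 | methyl (6E,10E)-13-[(2S,3S)-3-(tert-butyldimethylsilyloxymethyl)-3-methyloxiran-2-yl]-11-methyl-3-oxo-7-[(trimethylsilyl)methyl]trideca-6,10-dienoate | CC(C)(C)[Si](C)(C)OC[C@]1(C)O[C@H]1CC/C(C)=C/CC/C(C[Si](C)(C)C)=C\CCC(=O)CC(=O)OC | intermediate
19 | sodium (Z)-enolate of 18 | [Na+].CC(C)(C)[Si](C)(C)OC[C@]1(C)O[C@H]1CC/C(C)=C/CC/C(C[Si](C)(C)C)=C\CC/C([O-])=C/C(=O)OC | intermediate (not isolated)
20 | (2Z)-enol diethyl phosphate of 18 | CC(C)(C)[Si](C)(C)OC[C@]1(C)O[C@H]1CC/C(C)=C/CC/C(C[Si](C)(C)C)=C\CC/C(OP(=O)(OCC)OCC)=C/C(=O)OC | intermediate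
21 | methyl (2E,6E,10E)-13-[(2S,3S)-3-(tert-butyldimethylsilyloxymethyl)-3-methyloxiran-2-yl]-3,11-dimethyl-7-[(trimethylsilyl)methyl]trideca-2,6,10-trienoate | CC(C)(C)[Si](C)(C)OC[C@]1(C)O[C@H]1CC/C(C)=C/CC/C(C[Si](C)(C)C)=C\CC/C(C)=C/C(=O)OC | intermediate
22 | methyl 18-(tert-butyldimethylsilyloxy)-3β-hydroxy-9βH-labda-8(17),13E-dien-15-oate | C=C1CC[C@@H]2[C@](C)(CC[C@H](O)[C@@]2(C)CO[Si](C)(C)C(C)(C)C)[C@@H]1CC/C(C)=C/C(=O)OC | intermediate
23 | methyl 18-(tert-butyldimethylsilyloxy)-3-oxo-9βH-labda-8(17),13E-dien-15-oate | C=C1CC[C@@H]2[C@](C)(CCC(=O)[C@@]2(C)CO[Si](C)(C)C(C)(C)C)[C@@H]1CC/C(C)=C/C(=O)OC | intermediate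
24 | lithium C2=C3 enolate of 23 | [Li+].C=C1CC[C@@H]2[C@](C)(CC=C([O-])[C@@]2(C)CO[Si](C)(C)C(C)(C)C)[C@@H]1CC/C(C)=C/C(=O)OC | intermediate (not isolated)
25 | methyl 18-(tert-butyldimethylsilyloxy)-3-oxo-2α-(phenylthio)-9βH-labda-8(17),13E-dien-15-oate | C=C1CC[C@@H]2[C@](C)(C[C@@H](Sc3ccccc3)C(=O)[C@@]2(C)CO[Si](C)(C)C(C)(C)C)[C@@H]1CC/C(C)=C/C(=O)OC | intermediate
26 | methyl 18-(tert-butyldimethylsilyloxy)-3β-hydroxy-2α-(phenylthio)-9βH-labda-8(17),13E-dien-15-oate | C=C1CC[C@@H]2[C@](C)(C[C@@H](Sc3ccccc3)[C@H](O)[C@@]2(C)CO[Si](C)(C)C(C)(C)C)[C@@H]1CC/C(C)=C/C(=O)OC | intermediate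
27 | methyl 18-(tert-butyldimethylsilyloxy)-2-(phenylthio)-9βH-labda-2,8(17),13E-trien-15-oate | C=C1CC[C@@H]2[C@](C)(CC(Sc3ccccc3)=C[C@@]2(C)CO[Si](C)(C)C(C)(C)C)[C@@H]1CC/C(C)=C/C(=O)OC | intermediate
28 | methyl 18-(tert-butyldimethylsilyloxy)-2-oxo-9βH-labda-8(17),13E-dien-15-oate | C=C1CC[C@@H]2[C@](C)(CC(=O)C[C@@]2(C)CO[Si](C)(C)C(C)(C)C)[C@@H]1CC/C(C)=C/C(=O)OC | intermediate
29 | methyl 18-hydroxy-2-oxo-9βH-labda-8(17),13E-dien-15-oate | C=C1CC[C@@H]2[C@](C)(CC(=O)C[C@@]2(C)CO)[C@@H]1CC/C(C)=C/C(=O)OC | intermediate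
30 | methyl 2,18-dioxo-9βH-labda-8(17),13E-dien-15-oate | C=C1CC[C@@H]2[C@](C)(CC(=O)C[C@@]2(C)C=O)[C@@H]1CC/C(C)=C/C(=O)OC | intermediate
31 | 15-methoxy-2,15-dioxo-9βH-labda-8(17),13E-dien-18-oic acid | C=C1CC[C@@H]2[C@](C)(CC(=O)C[C@@]2(C)C(=O)O)[C@@H]1CC/C(C)=C/C(=O)OC | intermediate
32 | 2β-hydroxy-15-methoxy-15-oxo-9βH-labda-8(17),13E-dien-18-oic acid | C=C1CC[C@@H]2[C@](C)(C[C@H](O)C[C@@]2(C)C(=O)O)[C@@H]1CC/C(C)=C/C(=O)OC | intermediate
33 | 2β-hydroxy-9βH-labda-8(17),13E-diene-15,18-dioic acid | C=C1CC[C@@H]2[C@](C)(C[C@H](O)C[C@@]2(C)C(=O)O)[C@@H]1CC/C(C)=C/C(=O)O | target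

**Step count and risk**

Total step count: 24. Longest linear sequence: 24 steps (1 → 33).

Steps most likely to fail:

Step 14. Ring B closure demands an axial C11 chain in the second chair, so the cation formed after ring A may be lost by elimination or the activated epoxide may rearrange to a ketone before C9 attacks; a boat-like ring B would erode the C9 configuration. The fallback keeps the same two bonds but forms them by radical chemistry; it sets out from 16 and returns at 22. Keto ester 16 is phosphorylated (NaH, ClP(O)(OEt)2) to the (Z)-enol phosphate that still carries the C8 triflate F1. Excess Me2CuLi then replaces both the triflate and the phosphate by methyl with retention, giving the epoxy tetraenoate with a C8 methyl group and the same cis C7/C11 geometry F2. Treatment of this compound with Cp2TiCl (trivalent titanium, from Cp2TiCl2 and Mn dust, THF, rt) opens the epoxide homolytically to the C4 radical. Two 6-endo radical closures follow, and the tertiary C8 radical is trapped by a second titanium centre and leaves as the exocyclic C8=C17 alkene, so that aqueous acid work-up gives 22. In this variant C4 is set by the equatorial preference of the silyloxymethyl group, not by inversion, so lower selectivity at C4 would have to be accepted.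

Step 7. The trisubstituted epoxide may be attacked by triflic anhydride, or partial chelation of the enolate may erode the E geometry on which C9 depends. The fallback avoids the anhydride altogether; it sets out from 10 and returns at 18. Keto ester 10 is phosphorylated under amine conditions (Et3N, DMAP, ClP(O)(OEt)2, DMPU), which favour the non-chelated enolate, to give the (E)-enol diethyl phosphate F3. Reduction with i-Bu2AlH at −78 °C gives the allylic alcohol F4; MsCl/Et3N gives the mesylate F5 and LiBr the allylic bromide F6. Alkylation of the dilithium dianion 15 with this bromide gives the enol phosphate keto ester F7. Nickel-catalysed coupling of this unactivated enol phosphate with 17 (Ni(acac)2, THF, rt) then delivers 18.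

Step 18. The sulfamate may form slowly at the hindered C3 hydroxyl, or may ionise (sulfur participation or migration of a C4 substituent) before the syn elimination takes place. The fallback dispenses with the alcohol and the dehydration; it sets out from 25 and returns at 27. The 2-phenylthio ketone 25 is deprotonated at C2 (KN(SiMe3)2, THF, −78 °C) and O-triflated with PhNTf2 to the 2-phenylthio enol triflate F8. Palladium-catalysed formate reduction of the triflate (Pd(OAc)2, PPh3, Bu3N, HCO2H, DMF, 60 °C) then gives vinyl sulfide 27.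

**Further compounds**

F1 | step 14 | (Z)-enol diethyl phosphate of 16 retaining the C8 triflate | CC(C)(C)[Si](C)(C)OC[C@]1(C)O[C@H]1CC/C(C)=C/CC/C(OS(=O)(=O)C(F)(F)F)=C\CC/C(OP(=O)(OCC)OCC)=C/C(=O)OC
F2 | step 14 | methyl (2E,6Z,10E)-13-[(2S,3S)-3-(tert-butyldimethylsilyloxymethyl)-3-methyloxiran-2-yl]-3,7,11-trimethyltrideca-2,6,10-trienoate | CC(C)(C)[Si](C)(C)OC[C@]1(C)O[C@H]1CC/C(C)=C/CC/C(C)=C\CC/C(C)=C/C(=O)OC
F3 | step 7 | (2E)-enol diethyl phosphate of 10 | CC(C)(C)[Si](C)(C)OC[C@]1(C)O[C@H]1CC/C(C)=C/CC/C(OP(=O)(OCC)OCC)=C\C(=O)OC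
F4 | step 7 | allylic alcohol from F3 | CC(C)(C)[Si](C)(C)OC[C@]1(C)O[C@H]1CC/C(C)=C/CC/C(OP(=O)(OCC)OCC)=C\CO
F5 | step 7 | methanesulfonate of F4 | CC(C)(C)[Si](C)(C)OC[C@]1(C)O[C@H]1CC/C(C)=C/CC/C(OP(=O)(OCC)OCC)=C\COS(C)(=O)=O
F6 | step 7 | allylic bromide from F4 | CC(C)(C)[Si](C)(C)OC[C@]1(C)O[C@H]1CC/C(C)=C/CC/C(OP(=O)(OCC)OCC)=C\CBr
F7 | step 7 | methyl 3-oxo-7-(diethoxyphosphoryloxy) analogue of 16 | CC(C)(C)[Si](C)(C)OC[C@]1(C)O[C@H]1CC/C(C)=C/CC/C(OP(=O)(OCC)OCC)=C\CCC(=O)CC(=O)OC
F8 | step 18 | methyl 18-(tert-butyldimethylsilyloxy)-2-(phenylthio)-3-(trifluoromethylsulfonyloxy)-9βH-labda-2,8(17),13E-trien-15-oate | C=C1CC[C@@H]2[C@](C)(CC(Sc3ccccc3)=C(OS(=O)(=O)C(F)(F)F)[C@@]2(C)CO[Si](C)(C)C(C)(C)C)[C@@H]1CC/C(C)=C/C(=O)OC
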